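Ring A is cut at C1–C10 and C4–C5 (eremophilane numbering): C1–C4 become (E)-pent-3-en-2-one, ring B becomes the enolised 9,10-dione of a carane drawn from (+)-3-carene. One Robinson annulation makes both bonds: enolate carbon C5 adds to C4 anti to the cyclopropane, then C1 condenses with the C10 carbonyl. The step exploits the C2 ketone, which is 1,5 to C10 through C4–C5 and 1,3 through C1, and the cis C4/C5 methyl pair. The C7–C8–C11 cyclopropane of the precursor hides the isopropenyl group; a later homodienyl hydrogen shift cleaves C8–C11, delivers 10β-H and leaves a C8=C9 enol ether for both ester-bearing carbons.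

Key step: step 4

Remark on the chemistry: eremophilane numbering is used for every intermediate (ring A = C1–C5 and C10; ring B = C5–C10; C11 = the carbon with the geminal methyl groups, later the isopropenyl carbon). β is the face of the C5 methyl group in the target. Commercial (+)-3-carene is taken to be the (1S,6R) enantiomer, whose cyclopropane then lies on the β face.

Step 1
Reactants: 1 (+)-3-carene
Product: 3 4-isocaranol, via diisocaranylborane 2 (not isolated)
Conditions: BH3·THF (0.55 equiv), THF, 0 °C to rt; then 3 M NaOH, 30% H2O2, 0 to 40 °C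
Reagents that add atoms: hydrogen peroxide, OO
Why: Hydroboration–oxidation: syn, anti-Markovnikov addition of H–B from the α face, opposite to the gem-dimethylcyclopropane, should place oxygen on C10 (10α-OH, 5β-methyl); both new stereocentres are erased again in steps 2 to 4.

Step 2
Reactants: 3 4-isocaranol
Product: 4 4-isocaranone
Conditions: Dess–Martin periodinane, CH2Cl2, rt
Reagents that add atoms: none
Why: Dess–Martin oxidation of a secondary alcohol under neutral conditions that leave the cyclopropane untouched; no stereocentre is set.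

Step 3
Reactants: 4 4-isocaranone
Product: 5 carane diosphenol
Conditions: SeO2 (1.1 equiv), dioxane–H2O (20:1), 90 °C
Reagents that add atoms: selenium dioxide, O=[Se]=O
Why: Riley oxidation: SeO2 should attack the enol towards the C9 methylene (conjugated with the cyclopropane), and the resulting 9,10-dione can enolise only towards C5 because C8 is a cyclopropane carbon, so a single diosphenol is expected.

Step 4
Reactants: 5 carane diosphenol; 6 (E)-pent-3-en-2-one
Product: 9 tricyclic enedione, via Michael triketone 7 (not isolated), via cis-fused ketol 8 (not isolated)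
Conditions: 6 (2.5 equiv), t-BuOK (0.3 equiv), t-BuOH–THF, 25 to 65 °C
Reagents that add atoms: none
Why: Robinson annulation (Michael addition, then aldol condensation). t-BuOK deprotonates the enol of 5 and the enolate adds through C5, its only nucleophilic carbon, to C4 of 6 to give 7; proton transfer moves the new enolate to C1, which attacks the C10 carbonyl (attack on C9 would need a seven-membered ring), and loss of water from 8 gives 9. Ring A closes in the 6-(enolexo)-exo-trig mode. C5 is controlled by the gem-dimethylcyclopropane, whose endo methyl group covers the β face, so that C4 is bound on the α face and the C5 methyl group is left β. C4 is controlled by the staggered Michael transition state usual for (E)-pent-3-en-2-one and 2-methylcyclohexanone-type enolates, in which the acceptor chain (C3) lies over the tied-back ring methylene C6 and the C4 hydrogen lies between C10 and the C5 methyl group, which leaves the two methyl groups cis. The step needs C- over O-alkylation and a single site of reaction: oxa-Michael addition is reversible, C8 cannot be enolised, and the irreversible dehydration drains the equilibria towards 9.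

Step 5
Reactants: 9 tricyclic enedione
Product: 11 C9 TBS enol ether, via lithium C9 enolate 10 (not isolated)
Conditions: LiBH(s-Bu)3 (L-Selectride, 1.05 equiv), THF, −78 °C; then TBSOTf (1.2 equiv), −78 to 0 °C
Reagents that add atoms: tert-butyldimethylsilyl triflate, CC(C)(C)[Si](C)(C)OS(=O)(=O)C(F)(F)F
Why: Conjugate (1,4) hydride reduction of an enedione followed by O-silylation: the bulky borohydride can reach only the CH terminus C1 (C10 is fully substituted), which turns C1 into a methylene and releases the C9 enolate towards C10; no stereocentre is set.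

Step 6
Reactants: 11 C9 TBS enol ether
Product: 12 ring-opened C8=C9 TBS enol ether
Conditions: mesitylene (0.05 M), BHT (cat.), sealed tube, 220 °C
Reagents that add atoms: none
Why: Homodienyl [1,5]-hydrogen shift (retro-ene reaction) of a cis-2-methyl-1-vinylcyclopropane, the reaction type by which 2-carene opens on heating: a hydrogen of the endo C11 methyl group passes suprafacially to the β face of C10 (sets 10β-H, hence the cis-decalin), C8–C11 breaks, C11 becomes the isopropenyl group on C7 with the carene configuration kept, and the enol ether moves to C8=C9.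

Step 7
Reactants: 12 ring-opened C8=C9 TBS enol ether
Product: 13 8β-bromo diketone
Conditions: NBS (1.0 equiv), THF, −78 °C; aq. NaHCO3
Reagents that add atoms: N-bromosuccinimide, O=C1CCC(=O)N1Br
Why: Electrophilic α-bromination of a silyl enol ether, much faster than attack on the isopropenyl group at this temperature: bromine should enter axially from the convex β face (the α face is covered by axial C4) and set the 8β-bromide.

Step 8
Reactants: 13 8β-bromo diketone
Product: 14 8α-acetoxy diketone
Conditions: CsOAc (1.5 equiv), DMF, 0 °C to rt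
Reagents that add atoms: caesium acetate, CC(=O)[O-].[Cs+]
Why: SN2 displacement of an axial α-bromo ketone by acetate, accelerated by overlap of the C–Br bond with the carbonyl group, inverts C8 and sets the equatorial 8α-acetate, trans to the 7β-isopropenyl group.

Step 9
Reactants: 14 8α-acetoxy diketone
Product: 15 C2 ethylene ketal
Conditions: TMSOCH2CH2OTMS (1.5 equiv), TMSOTf (5 mol %), CH2Cl2, −78 to −30 °C; pyridine quench
Reagents that add atoms: 1,2-bis(trimethylsilyloxy)ethane, C[Si](C)(C)OCCO[Si](C)(C)C
Why: Chemoselective aprotic ketalisation under TMSOTf catalysis: the unhindered C2 ketone reacts, the C9 ketone flanked by C10 and the acetoxy carbon does not, and the cold conditions should spare the epimerisable C8 and C10.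

Step 10
Reactants: 15 C2 ethylene ketal
Product: 16 9α-alcohol
Conditions: NaBH4, CeCl3·7H2O, MeOH–THF, −40 °C
Reagents that add atoms: none
Why: Luche-type 1,2-reduction: axial approach from the α face is blocked by axial C4, so hydride should arrive from the convex β face and set the axial 9α-alcohol, cis to the acetate.

Step 11
Reactants: 16 9α-alcohol
Product: 17 ketal diester
Conditions: 3-methylbut-2-enoyl chloride (3 equiv), pyridine, DMAP (0.2 equiv), CH2Cl2, 0 to 40 °C
Reagents that add atoms: 3-methylbut-2-enoyl chloride (senecioyl chloride), CC(C)=CC(=O)Cl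
Why: DMAP-catalysed acylation (nucleophilic catalysis) of the hindered axial 9α-alcohol; pyridine in place of a trialkylamine limits ketene formation and deconjugation of the senecioate, and no stereocentre changes.

Step 12
Reactants: 17 ketal diester
Product: 18 target
Conditions: PPTS (0.2 equiv), acetone–H2O (10:1), 50 °C
Reagents that add atoms: water, O
Why: Acid-catalysed hydrolysis of the dioxolane under mild PPTS conditions that should leave both esters, the isopropenyl group and all six stereocentres untouched.

Compound list
1 | (+)-3-carene, (1S,6R)-3,7,7-trimethylbicyclo[4.1.0]hept-3-ene (C5=C10 alkene, β-cyclopropane C7–C8–C11) | CC1(C)[C@H]2CC(C)=CC[C@@H]12 | starting material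
2 | bis(4-isocaranyl)borane (boron on C10 from the α face, 5β-methyl) | B([C@@H]1C[C@@H]2[C@H](C[C@H]1C)C2(C)C)[C@@H]1C[C@@H]2[C@H](C[C@H]1C)C2(C)C | intermediate
3 | 4-isocaranol (10α-OH, 5β-methyl, β-cyclopropane) | CC1(C)[C@H]2C[C@@H](C)[C@H](O)C[C@@H]12 | intermediate
4 | 4-isocaranone (C10 ketone, 5β-methyl, β-cyclopropane) | CC1(C)[C@H]2C[C@@H](C)C(=O)C[C@@H]12 | intermediate
5 | carane diosphenol, 4-hydroxycar-3-en-5-one (C9 ketone, C10 enol OH, C5=C10, β-cyclopropane) | CC1(C)[C@H]2CC(C)=C(O)C(=O)[C@@H]12 | intermediate
6 | (E)-pent-3-en-2-one | C/C=C/C(C)=O | starting material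
7 | Michael triketone (carane-9,10-dione; C5 carries β-methyl and the α-(4-oxopentan-2-yl) chain, C4 as in the target) | CC1(C)[C@H]2C[C@](C)([C@@H](C)CC(C)=O)C(=O)C(=O)[C@@H]12 | intermediate
8 | cis-fused ketol (10β-OH, C1 on the α face, C2 and C9 ketones, 4β,5β-dimethyl) | CC1(C)[C@H]2C[C@@]3(C)[C@](O)(CC(=O)C[C@@H]3C)C(=O)[C@@H]12 | intermediate
9 | tricyclic enedione (1(10)-ene-2,9-dione, 4β,5β-dimethyl, β-cyclopropane C7–C8–C11) | CC1(C)[C@H]2C[C@@]3(C)C(=CC(=O)C[C@@H]3C)C(=O)[C@@H]12 | intermediate
10 | lithium C9 enolate (C9=C10, C2 ketone, cyclopropane intact) | CC1(C)[C@H]2C[C@@]3(C)C(CC(=O)C[C@@H]3C)=C([O-])[C@@H]12.[Li+] | intermediate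
11 | C9 TBS enol ether (C9=C10, C2 ketone, 4β,5β-dimethyl, β-cyclopropane) | CC1(C)[C@H]2C[C@@]3(C)C(CC(=O)C[C@@H]3C)=C(O[Si](C)(C)C(C)(C)C)[C@@H]12 | intermediate
12 | 9-(tert-butyldimethylsilyloxy)-10βH-eremophila-8,11-dien-2-one (4β,5β-dimethyl, 7β-isopropenyl) | C=C(C)[C@H]1C[C@@]2(C)[C@H](CC(=O)C[C@@H]2C)C(O[Si](C)(C)C(C)(C)C)=C1 | intermediate
13 | 8β-bromo-10βH-eremophil-11-ene-2,9-dione | C=C(C)[C@H]1C[C@@]2(C)[C@H](CC(=O)C[C@@H]2C)C(=O)[C@H]1Br | intermediate
14 | 8α-acetoxy-10βH-eremophil-11-ene-2,9-dione | C=C(C)[C@H]1C[C@@]2(C)[C@H](CC(=O)C[C@@H]2C)C(=O)[C@@H]1OC(C)=O | intermediate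
15 | 8α-acetoxy-2,2-ethylenedioxy-10βH-eremophil-11-en-9-one | C=C(C)[C@H]1C[C@@]2(C)[C@H](CC3(OCCO3)C[C@@H]2C)C(=O)[C@@H]1OC(C)=O | intermediate
16 | 8α-acetoxy-2,2-ethylenedioxy-10βH-eremophil-11-en-9α-ol | C=C(C)[C@H]1C[C@@]2(C)[C@H](CC3(OCCO3)C[C@@H]2C)[C@H](O)[C@@H]1OC(C)=O | intermediate
17 | 8α-acetoxy-2,2-ethylenedioxy-9α-(3-methylbut-2-enoyloxy)-10βH-eremophil-11-ene | C=C(C)[C@H]1C[C@@]2(C)[C@H](CC3(OCCO3)C[C@@H]2C)[C@H](OC(=O)C=C(C)C)[C@@H]1OC(C)=O | intermediate
18 | 8α-acetoxy-9α-(3-methylbut-2-enoyloxy)-10βH-eremophil-11-en-2-one (4β,5β-dimethyl, 7β-isopropenyl) | C=C(C)[C@H]1C[C@@]2(C)[C@H](CC(=O)C[C@@H]2C)[C@H](OC(=O)C=C(C)C)[C@@H]1OC(C)=O | target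

Total step count: 12. Longest linear sequence: 12 steps (1 to 18).

Steps most likely to fail

1. Step 4 (key step).
- What may go wrong: the Michael addition builds a quaternary carbon next to a tertiary one. It may be too slow against retro-Michael reaction, polymerisation of 6 and base-induced cleavage of the non-enolisable 1,2-dione. Facial discrimination at C4 may also be low.
- Fallback: annulate before the C9 oxygen is in place. It sets out from 4. The thermodynamic C5 enolate of this simple 2-methylcyclohexanone-type ketone (NaOEt, EtOH, 6, 0 °C to reflux) should undergo the classical Robinson annulation, again anti to the cyclopropane, to the tricyclic 1(10)-en-2-one F1. Its C9 methylene, γ to the enone and next to the cyclopropane, is then oxidised to the ketone (t-BuOOH, Rh2(caprolactamate)4, K2CO3, CH2Cl2). This comes back to the route at 9.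

2. Step 5.
- What may go wrong: 1,2-reduction of the unhindered C2 carbonyl may compete, and proton transfer between the C9 enolate and the new C2 ketone may occur before silylation. Either would scramble the position of the enol ether.
- Fallback: separate reduction, protection and enolisation. It sets out from 9. Zn in AcOH should reduce the enedione to the saturated tricyclic 2,9-dione F2 (C10 epimers, of no consequence). Ketalisation as in step 9 protects only the C2 ketone, giving the mono-ketal F3. Soft enolisation of the remaining ketone (TBSOTf, Et3N), possible only towards C10, gives the ketal enol ether F4. Thermolysis as in step 6 gives the ring-opened ketal enol ether F5, and bromination as in step 7 gives the ketal 8β-bromo ketone F6. Acetate displacement as in step 8 then comes back to the route at 15, so step 9 is no longer needed.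

3. Step 8.
- What may go wrong: loss of HBr towards C7 (the 7α-hydrogen is anti-periplanar to the axial bromide) and enolisation-driven epimerisation at C8 or C10 under the basic acetate conditions.
- Fallback: bring in oxygen first and invert it under neutral conditions. It sets out from 12. Rubottom oxidation (DMDO, 1.0 equiv, acetone–CH2Cl2, −78 °C, then HF·pyridine) should attack the same convex β face and give the 8β-hydroxy diketone F7. A Mitsunobu reaction (PPh3, DIAD, AcOH, toluene, 0 °C) then inverts C8 and comes back to the route at 14.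

Further compounds
F1 | step 4 | tricyclic 1(10)-en-2-one (C9 methylene, 4β,5β-dimethyl, β-cyclopropane) | CC1(C)[C@H]2C[C@@]3(C)C(=CC(=O)C[C@@H]3C)C[C@@H]12
F2 | step 5 | saturated tricyclic 2,9-dione (C10 epimers) | CC1(C)[C@H]2C[C@@]3(C)C(CC(=O)C[C@@H]3C)C(=O)[C@@H]12
F3 | step 5 | C2 ethylene ketal of F2 | CC1(C)[C@H]2C[C@@]3(C)C(CC4(OCCO4)C[C@@H]3C)C(=O)[C@@H]12
F4 | step 5 | C9 TBS enol ether (C9=C10) of F3 | CC1(C)[C@H]2C[C@@]3(C)C(CC4(OCCO4)C[C@@H]3C)=C(O[Si](C)(C)C(C)(C)C)[C@@H]12
F5 | step 5 | C2 ethylene ketal of 12 | C=C(C)[C@H]1C[C@@]2(C)[C@H](CC3(OCCO3)C[C@@H]2C)C(O[Si](C)(C)C(C)(C)C)=C1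
F6 | step 5 | C2 ethylene ketal of 13 | C=C(C)[C@H]1C[C@@]2(C)[C@H](CC3(OCCO3)C[C@@H]2C)C(=O)[C@H]1Br
F7 | step 8 | 8β-hydroxy-10βH-eremophil-11-ene-2,9-dione | C=C(C)[C@H]1C[C@@]2(C)[C@H](CC(=O)C[C@@H]2C)C(=O)[C@H]1O
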